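**Plan**
Ring atoms are called C1 (CH bearing the first coumarinyl), C2=C3(CH3), C4H2, C5(CH3)2 and C6 (CH); C7 is the carbinol carbon. Retrosynthetic cuts, in order: C7–H (ketone reduction); C3–CH3 (methyl coupling of an enol triflate, so C3 becomes a ring ketone); C5–C6 (ring); C1–C6 (chain); the styryl C=C of a dienone; the C8–C bonds to the coumarin.
Enabling feature: the carbocycle is a 3,5,5-trimethylcyclohexene in which C3 and C7 are 1,5-related. With both at the ketone level, C5 is the β-carbon of a C3(=O)–C4H=C5(CH3)2 enone and C6 the α-carbon of the aryl ketone, so the ring closes by one intramolecular Michael addition.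
Forward order: 5,7-dimethoxycoumarin → 8-carbaldehyde → β-keto ester (donor) and styryl isobutenyl ketone (acceptor) → Michael union (C1–C6) → decarboxylation → ring closure (C5–C6) → C3 ketone to C2=C3–CH3 → C7 reduction.
Stereochemistry: C1 from the amine-catalysed Michael addition; C6 by thermodynamic trans placement next to the C1 aryl group; C7 by Felkin–Anh hydride addition anti to C5.

Key step: step 7

Remark: electrophilic substitution of 5,7-dimethoxycoumarin is taken to occur at C8 (para to the 5-methoxy group), not at C6 or C3.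

Step 1
Reactants: 1 5,7-dimethoxy-2H-chromen-2-one
Product: 3 5,7-dimethoxy-2-oxo-2H-chromene-8-carbaldehyde, via alpha-chloro ether 2 (not isolated)
Conditions: Cl2CHOMe, TiCl4, CH2Cl2, 0 °C → 25 °C; then H2O
Reagents that add atoms: dichloromethyl methyl ether COC(Cl)Cl; water O
Why: Rieche formylation (Friedel–Crafts attack of the TiCl4-activated chloro(methoxy)carbenium ion) should go to C8, the position para to the 5-methoxy and ortho to the 7-methoxy group and less crowded than C6, and hydrolysis of the chloro ether frees the aldehyde.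

Step 2
Reactants: 3 5,7-dimethoxy-2-oxo-2H-chromene-8-carbaldehyde; 4 tert-butyl bromoacetate
Product: 6 tert-butyl 3-(5,7-dimethoxy-2-oxo-2H-chromen-8-yl)-3-hydroxypropanoate (racemic), via Reformatsky reagent 5 (not isolated)
Conditions: Zn (TMSCl-activated), THF, 50 °C; then 3, 25 °C; H2O work-up
Reagents that add atoms: none
Why: Reformatsky reaction, in which the zinc enolate adds to the aldehyde and ignores the lactone; the new carbinol centre is not controlled and is erased in step 3.

Step 3
Reactants: 6 tert-butyl 3-(5,7-dimethoxy-2-oxo-2H-chromen-8-yl)-3-hydroxypropanoate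
Product: 7 tert-butyl 3-(5,7-dimethoxy-2-oxo-2H-chromen-8-yl)-3-oxopropanoate
Conditions: Dess–Martin periodinane, CH2Cl2, 25 °C
Reagents that add atoms: none
Why: Dess–Martin oxidation should convert the secondary benzylic alcohol into the β-keto ester under neutral conditions that spare the lactone and the tert-butyl ester.

Step 4
Reactants: 3 5,7-dimethoxy-2-oxo-2H-chromene-8-carbaldehyde; 8 4-methylpent-3-en-2-one
Product: 11 5,7-dimethoxy-8-[(1E)-5-methyl-3-oxohexa-1,4-dien-1-yl]-2H-chromen-2-one, via lithium dienolate 9 (not isolated), via aldol adduct 10 (not isolated)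
Conditions: 8, LiN(i-Pr)2, THF, −78 °C; then 3, −78 °C; AcOH; then p-TsOH·H2O (cat.), toluene, 40 °C
Reagents that add atoms: none
Why: Aldol condensation: kinetic deprotonation of the methyl group of 8 gives the cross-conjugated enolate, which adds to the aldehyde, and acid-catalysed dehydration through the electron-rich benzylic position should give the (E)-dienone.

Step 5
Reactants: 7 tert-butyl 3-(5,7-dimethoxy-2-oxo-2H-chromen-8-yl)-3-oxopropanoate; 11 5,7-dimethoxy-8-[(1E)-5-methyl-3-oxohexa-1,4-dien-1-yl]-2H-chromen-2-one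
Product: 12 tert-butyl (3S)-2-(5,7-dimethoxy-2-oxo-2H-chromene-8-carbonyl)-3-(5,7-dimethoxy-2-oxo-2H-chromen-8-yl)-7-methyl-5-oxooct-6-enoate (both C2 epimers)
Conditions: 9-amino-9-deoxy-epi-quinidine (20 mol %), CF3CO2H (40 mol %), toluene, 40 °C
Reagents that add atoms: none
Why: Enantioselective Michael addition under iminium catalysis, in which the primary amine condenses with the unhindered dienone carbonyl, the enol of 7 adds to the aryl-bearing β-carbon C1 (the β,β-dimethyl terminus C5 being too hindered for intermolecular attack) and the cinchona scaffold should shield one face of the (E)-iminium ion so that C1 forms as (S), the quinine-derived pseudoenantiomer being at hand if the facial sense proves opposite; the ester-bearing carbon is not controlled and loses its stereochemistry in step 6.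

Step 6
Reactants: 12 tert-butyl (3S)-2-(5,7-dimethoxy-2-oxo-2H-chromene-8-carbonyl)-3-(5,7-dimethoxy-2-oxo-2H-chromen-8-yl)-7-methyl-5-oxooct-6-enoate
Product: 14 (3S)-1,3-bis(5,7-dimethoxy-2-oxo-2H-chromen-8-yl)-7-methyloct-6-ene-1,5-dione, via beta-keto acid 13 (not isolated)
Conditions: CF3CO2H, CH2Cl2, 25 °C; then toluene, 70 °C
Reagents that add atoms: none
Why: Acidolysis of the tert-butyl ester (loss of 2-methylpropene) followed by thermal decarboxylation of the β-keto acid through its cyclic transition state should remove the activating group without touching the C1 stereocentre.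

Step 7
Reactants: 14 (3S)-1,3-bis(5,7-dimethoxy-2-oxo-2H-chromen-8-yl)-7-methyloct-6-ene-1,5-dione
Product: 15 (3S,4R)-3-(5,7-dimethoxy-2-oxo-2H-chromen-8-yl)-4-(5,7-dimethoxy-2-oxo-2H-chromene-8-carbonyl)-5,5-dimethylcyclohexan-1-one
Conditions: KOt-Bu (20 mol %), THF–t-BuOH, 0 → 25 °C; AcOH
Reagents that add atoms: none
Why: KOt-Bu reversibly forms the enolate of the aryl ketone at C6, which adds to C5, the β-carbon of the 4-methylpent-3-en-2-one unit, to make the C5–C6 bond and the quaternary gem-dimethyl carbon, and the ring enolate is then protonated by t-BuOH. The closest known reaction type is the intramolecular Michael addition of a ketone enolate to a β,β-dimethyl enone, as in isophorone-type ring formation and double Michael annulations of divinyl ketones. The six-membered ring closes in the 6-(enolexo)-endo-trig mode. The new stereocentre C6 remains epimerisable α to the aryl ketone and should settle trans to the C1 coumarinyl group with both substituents equatorial, so it is controlled thermodynamically by the C1 centre set in step 5. The step needs chemoselectivity among three enolisable positions, and ring size secures it: only C6 reaches an acceptor carbon through a six-membered transition state, whereas the aldol alternatives are four-membered or engage the hindered, electron-rich aryl ketone and are reversible. Catalytic base at or below room temperature should keep retro-Michael cleavage at C1 from eroding the enantiomeric purity.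

Step 8
Reactants: 15 (3S,4R)-3-(5,7-dimethoxy-2-oxo-2H-chromen-8-yl)-4-(5,7-dimethoxy-2-oxo-2H-chromene-8-carbonyl)-5,5-dimethylcyclohexan-1-one
Product: 17 (3S,4R)-3-(5,7-dimethoxy-2-oxo-2H-chromen-8-yl)-4-(5,7-dimethoxy-2-oxo-2H-chromene-8-carbonyl)-5,5-dimethylcyclohex-1-en-1-yl trifluoromethanesulfonate, via potassium enolate 16 (not isolated)
Conditions: KN(SiMe3)2, THF, −78 °C; then N-(5-chloropyridin-2-yl)bis(trifluoromethanesulfonimide), −78 °C; H2O
Reagents that add atoms: N-(5-chloropyridin-2-yl)bis(trifluoromethanesulfonimide) FC(F)(F)S(=O)(=O)N(c1ccc(Cl)cn1)S(=O)(=O)C(F)(F)F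
Why: Enol triflate formation: kinetic deprotonation by the hindered amide should occur at the ring CH2 (C2) next to CH(aryl) and not at the neopentyl CH2 (C4) next to C(CH3)2 or the shielded methine C6, and O-sulfonylation at −78 °C fixes the C2=C3 double bond.

Step 9
Reactants: 17 (3S,4R)-3-(5,7-dimethoxy-2-oxo-2H-chromen-8-yl)-4-(5,7-dimethoxy-2-oxo-2H-chromene-8-carbonyl)-5,5-dimethylcyclohex-1-en-1-yl trifluoromethanesulfonate
Product: 18 8-[(1S,6R)-6-(5,7-dimethoxy-2-oxo-2H-chromene-8-carbonyl)-3,5,5-trimethylcyclohex-2-en-1-yl]-5,7-dimethoxy-2H-chromen-2-one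
Conditions: MeZnCl, Pd(PPh3)4 (5 mol %), THF, 25 → 50 °C
Reagents that add atoms: methylzinc chloride C[Zn]Cl
Why: Negishi cross-coupling of the enol triflate under zerovalent palladium catalysis should install the C3 methyl group without moving the double bond, the organozinc reagent being inert toward the ketone and the lactones.

Step 10
Reactants: 18 8-[(1S,6R)-6-(5,7-dimethoxy-2-oxo-2H-chromene-8-carbonyl)-3,5,5-trimethylcyclohex-2-en-1-yl]-5,7-dimethoxy-2H-chromen-2-one
Product: 19 8-[(1S,6R)-6-[(R)-(5,7-dimethoxy-2-oxo-2H-chromen-8-yl)(hydroxy)methyl]-3,5,5-trimethylcyclohex-2-en-1-yl]-5,7-dimethoxy-2H-chromen-2-one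
Conditions: NaBH4, CeCl3·7H2O, MeOH–THF, −20 → 0 °C
Reagents that add atoms: none
Why: Luche reduction (1,2-selective, sparing the coumarin lactones) should follow the Felkin–Anh model, hydride approaching anti to the quaternary C5 with the aryl group eclipsing the C6–H bond, which sets C7 as (R).

**Compound list**
1 | 5,7-dimethoxy-2H-chromen-2-one (5,7-dimethoxycoumarin) | COc1cc(OC)c2ccc(=O)oc2c1 | starting material
2 | 8-[chloro(methoxy)methyl]-5,7-dimethoxy-2H-chromen-2-one | COc1cc(OC)c2ccc(=O)oc2c1C(Cl)OC | intermediate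
3 | 5,7-dimethoxy-2-oxo-2H-chromene-8-carbaldehyde | COc1cc(OC)c2ccc(=O)oc2c1C=O | intermediate
4 | tert-butyl bromoacetate | CC(C)(C)OC(=O)CBr | starting material
5 | tert-butyl (bromozincio)acetate | CC(C)(C)OC(=O)C[Zn]Br | intermediate
6 | tert-butyl 3-(5,7-dimethoxy-2-oxo-2H-chromen-8-yl)-3-hydroxypropanoate (racemic) | COc1cc(OC)c2ccc(=O)oc2c1C(O)CC(=O)OC(C)(C)C | intermediate
7 | tert-butyl 3-(5,7-dimethoxy-2-oxo-2H-chromen-8-yl)-3-oxopropanoate | COc1cc(OC)c2ccc(=O)oc2c1C(=O)CC(=O)OC(C)(C)C | intermediate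
8 | 4-methylpent-3-en-2-one (mesityl oxide) | CC(=O)C=C(C)C | starting material
9 | lithium 4-methylpenta-1,3-dien-2-olate | [Li+].C=C([O-])C=C(C)C | intermediate
10 | 8-(1-hydroxy-5-methyl-3-oxohex-4-en-1-yl)-5,7-dimethoxy-2H-chromen-2-one (racemic) | COc1cc(OC)c2ccc(=O)oc2c1C(O)CC(=O)C=C(C)C | intermediate
11 | 5,7-dimethoxy-8-[(1E)-5-methyl-3-oxohexa-1,4-dien-1-yl]-2H-chromen-2-one | COc1cc(OC)c2ccc(=O)oc2c1/C=C/C(=O)C=C(C)C | intermediate
12 | tert-butyl (3S)-2-(5,7-dimethoxy-2-oxo-2H-chromene-8-carbonyl)-3-(5,7-dimethoxy-2-oxo-2H-chromen-8-yl)-7-methyl-5-oxooct-6-enoate | COc1cc(OC)c2ccc(=O)oc2c1[C@@H](CC(=O)C=C(C)C)C(C(=O)OC(C)(C)C)C(=O)c1c(OC)cc(OC)c2ccc(=O)oc12 | intermediate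
13 | (3S)-2-(5,7-dimethoxy-2-oxo-2H-chromene-8-carbonyl)-3-(5,7-dimethoxy-2-oxo-2H-chromen-8-yl)-7-methyl-5-oxooct-6-enoic acid | COc1cc(OC)c2ccc(=O)oc2c1[C@@H](CC(=O)C=C(C)C)C(C(=O)O)C(=O)c1c(OC)cc(OC)c2ccc(=O)oc12 | intermediate
14 | (3S)-1,3-bis(5,7-dimethoxy-2-oxo-2H-chromen-8-yl)-7-methyloct-6-ene-1,5-dione | COc1cc(OC)c2ccc(=O)oc2c1[C@@H](CC(=O)C=C(C)C)CC(=O)c1c(OC)cc(OC)c2ccc(=O)oc12 | intermediate
15 | (3S,4R)-3-(5,7-dimethoxy-2-oxo-2H-chromen-8-yl)-4-(5,7-dimethoxy-2-oxo-2H-chromene-8-carbonyl)-5,5-dimethylcyclohexan-1-one | COc1cc(OC)c2ccc(=O)oc2c1[C@H]1CC(=O)CC(C)(C)[C@@H]1C(=O)c1c(OC)cc(OC)c2ccc(=O)oc12 | intermediate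
16 | potassium (3S,4R)-3-(5,7-dimethoxy-2-oxo-2H-chromen-8-yl)-4-(5,7-dimethoxy-2-oxo-2H-chromene-8-carbonyl)-5,5-dimethylcyclohex-1-en-1-olate | [K+].COc1cc(OC)c2ccc(=O)oc2c1[C@H]1C=C([O-])CC(C)(C)[C@@H]1C(=O)c1c(OC)cc(OC)c2ccc(=O)oc12 | intermediate
17 | (3S,4R)-3-(5,7-dimethoxy-2-oxo-2H-chromen-8-yl)-4-(5,7-dimethoxy-2-oxo-2H-chromene-8-carbonyl)-5,5-dimethylcyclohex-1-en-1-yl trifluoromethanesulfonate | COc1cc(OC)c2ccc(=O)oc2c1[C@H]1C=C(OS(=O)(=O)C(F)(F)F)CC(C)(C)[C@@H]1C(=O)c1c(OC)cc(OC)c2ccc(=O)oc12 | intermediate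
18 | 8-[(1S,6R)-6-(5,7-dimethoxy-2-oxo-2H-chromene-8-carbonyl)-3,5,5-trimethylcyclohex-2-en-1-yl]-5,7-dimethoxy-2H-chromen-2-one | COc1cc(OC)c2ccc(=O)oc2c1[C@H]1C=C(C)CC(C)(C)[C@@H]1C(=O)c1c(OC)cc(OC)c2ccc(=O)oc12 | intermediate
19 | 8-[(1S,6R)-6-[(R)-(5,7-dimethoxy-2-oxo-2H-chromen-8-yl)(hydroxy)methyl]-3,5,5-trimethylcyclohex-2-en-1-yl]-5,7-dimethoxy-2H-chromen-2-one | COc1cc(OC)c2ccc(=O)oc2c1[C@H]1C=C(C)CC(C)(C)[C@@H]1[C@@H](O)c1c(OC)cc(OC)c2ccc(=O)oc12 | target

Total step count: 10. Longest linear sequence: 9 steps (steps 1, 2, 3, 5, 6, 7, 8, 9, 10; step 4 is the branch that makes the acceptor).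

**Steps most likely to fail**

Step 5. The conjugate addition may be slow at a β-carbon that is flanked by two ortho oxygen substituents and deactivated by the electron-rich ring, and the cross-conjugated iminium ion may give insufficient facial discrimination. The fallback sets out from 3 and 7 and comes back at 14; it moves the enantioselective event to an enal, the substrate class on which secondary-amine iminium catalysis is most reliable. Wittig reaction of 3 with (triphenylphosphoranylidene)acetaldehyde gives (2E)-3-(5,7-dimethoxy-2-oxo-2H-chromen-8-yl)prop-2-enal F1. Michael addition of 7 to F1 under catalysis by α,α-diphenylprolinol trimethylsilyl ether (the enantiomer that places the nucleophile on the required face) gives tert-butyl (3S)-2-(5,7-dimethoxy-2-oxo-2H-chromene-8-carbonyl)-3-(5,7-dimethoxy-2-oxo-2H-chromen-8-yl)-5-oxopentanoate F2. Trifluoroacetic acid cleaves the ester to (3S)-2-(5,7-dimethoxy-2-oxo-2H-chromene-8-carbonyl)-3-(5,7-dimethoxy-2-oxo-2H-chromen-8-yl)-5-oxopentanoic acid F3, which is not isolated and loses CO2 on warming to give (3S)-3,5-bis(5,7-dimethoxy-2-oxo-2H-chromen-8-yl)-5-oxopentanal F4. Nozaki–Hiyama–Kishi addition of 1-bromo-2-methylprop-1-ene (CrCl2, NiCl2 cat., DMF) to the aldehyde, which the hindered aryl ketone should not rival, gives (3S)-1,3-bis(5,7-dimethoxy-2-oxo-2H-chromen-8-yl)-5-hydroxy-7-methyloct-6-en-1-one F5. Dess–Martin oxidation of the allylic alcohol then returns the route to 14.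

Step 8. Regiocontrol of the enolisation may be lost, by proton removal at C4 or by enolate equilibration before sulfonylation, which would place the double bond at C3=C4. The fallback sets out from 15 and comes back at 18, replacing enolate chemistry by carbonyl addition and elimination. MeMgBr premixed with anhydrous CeCl3 (THF, −78 °C) should add only to the unhindered ring ketone and give 8-[(1S,2R)-2-(5,7-dimethoxy-2-oxo-2H-chromene-8-carbonyl)-5-hydroxy-3,3,5-trimethylcyclohexyl]-5,7-dimethoxy-2H-chromen-2-one F6. Syn-dehydration of this tertiary alcohol with methyl N-(triethylammoniosulfonyl)carbamate in warm toluene should take the more accessible C2 hydrogen in preference to the neopentyl C4 hydrogens and give 18, from which any isomeric alkene is separated.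

Step 10. Hydride may be delivered to the wrong face of the hindered aryl ketone, or forcing conditions may lead to conjugate reduction or opening of the coumarin lactones. The fallback sets out from 18 and comes back at 19: a catalyst-controlled oxazaborolidine (Corey–Bakshi–Shibata) reduction with catecholborane at low temperature, using the catalyst antipode matched to the required (R) carbinol. This replaces substrate control by reagent control and uses a borane that leaves lactones and the ring alkene alone. Any C7 epimer formed in the main step is returned to 18 by Dess–Martin oxidation. No new compound is made.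

**Further compounds**
F1 | step 5 | (2E)-3-(5,7-dimethoxy-2-oxo-2H-chromen-8-yl)prop-2-enal | COc1cc(OC)c2ccc(=O)oc2c1/C=C/C=O
F2 | step 5 | tert-butyl (3S)-2-(5,7-dimethoxy-2-oxo-2H-chromene-8-carbonyl)-3-(5,7-dimethoxy-2-oxo-2H-chromen-8-yl)-5-oxopentanoate | COc1cc(OC)c2ccc(=O)oc2c1[C@@H](CC=O)C(C(=O)OC(C)(C)C)C(=O)c1c(OC)cc(OC)c2ccc(=O)oc12
F3 | step 5 | (3S)-2-(5,7-dimethoxy-2-oxo-2H-chromene-8-carbonyl)-3-(5,7-dimethoxy-2-oxo-2H-chromen-8-yl)-5-oxopentanoic acid | COc1cc(OC)c2ccc(=O)oc2c1[C@@H](CC=O)C(C(=O)O)C(=O)c1c(OC)cc(OC)c2ccc(=O)oc12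
F4 | step 5 | (3S)-3,5-bis(5,7-dimethoxy-2-oxo-2H-chromen-8-yl)-5-oxopentanal | COc1cc(OC)c2ccc(=O)oc2c1[C@@H](CC=O)CC(=O)c1c(OC)cc(OC)c2ccc(=O)oc12
F5 | step 5 | (3S)-1,3-bis(5,7-dimethoxy-2-oxo-2H-chromen-8-yl)-5-hydroxy-7-methyloct-6-en-1-one | COc1cc(OC)c2ccc(=O)oc2c1[C@@H](CC(O)C=C(C)C)CC(=O)c1c(OC)cc(OC)c2ccc(=O)oc12
F6 | step 8 | 8-[(1S,2R)-2-(5,7-dimethoxy-2-oxo-2H-chromene-8-carbonyl)-5-hydroxy-3,3,5-trimethylcyclohexyl]-5,7-dimethoxy-2H-chromen-2-one | COc1cc(OC)c2ccc(=O)oc2c1[C@H]1CC(C)(O)CC(C)(C)[C@@H]1C(=O)c1c(OC)cc(OC)c2ccc(=O)oc12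
F0 | step 10 | none | none
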